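**Strategy.** The route rests on making the C5–C6 bond (ring-B methylene C5 to spiro carbon C6, chamigrene numbering) as the C=C of a cyclohexenyl ketone, by intramolecular Horner–Wadsworth–Emmons closure of an acyclic keto-phosphonate aldehyde. Because C6 is alpha to C7, the latent ketone behind the methylidene group, this step closes ring B and puts its only sp2 arm on C5. Conjugate hydrosilylation then writes a defined enol-ether geometry at C6=C7, and a bromiranium spirocyclisation onto C6 reads it out as the C6 and C10 configuration of ring A. One catalytic double epoxidation supplies all absolute stereochemistry; the key-step precursor carries no stereochemical information.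

Key step: step 5

Assumption: atoms are numbered as in chamigrene (C6 spiro; ring B = C1–C6 with C2–Br and C3–Cl/CH3; ring A = C6–C11 with C7 methylidene, C10–Br, C11 gem-dimethyl); the facial sense of the D-fructose-derived ketone is taken from its known behaviour with 1-phenylcyclohexene, and 4-methyl-3,6-dihydro-2H-pyran is taken as a commercial material.

Step 1
Reactants: 1 dimethyl (2-oxopropyl)phosphonate; 2 1-bromo-3-methylbut-2-ene
Product: 3 dimethyl (6-methyl-2-oxohept-5-en-1-yl)phosphonate
Conditions: NaH, THF, 0 °C; n-BuLi, 0 °C; then 2, 0 °C to rt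
Reagents that add atoms: none
Why: Dianion alkylation of a β-keto phosphonate: the second deprotonation creates the more nucleophilic terminal carbanion, which should displace bromide from the primary allylic halide (SN2) at the γ-carbon only.

Step 2
Reactants: 4 4-methyl-3,6-dihydro-2H-pyran
Product: 5 (3Z)-5-bromo-3-methylpent-3-en-1-yl acetate
Conditions: AcBr, ZnCl2 (cat.), CH2Cl2, 0 °C
Reagents that add atoms: acetyl bromide, CC(=O)Br
Why: Acylative cleavage of a cyclic allyl ether: O-acylation followed by bromide attack at the allylic CH2 (SN2) should open the ring regioselectively, the (Z)-geometry of the alkene being inherited from the ring.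

Step 3
Reactants: 3 dimethyl (6-methyl-2-oxohept-5-en-1-yl)phosphonate; 5 (3Z)-5-bromo-3-methylpent-3-en-1-yl acetate
Product: 6 dimethyl [(3Z)-6-acetoxy-4-methyl-1-(5-methylhex-4-enoyl)hex-3-en-1-yl]phosphonate (racemic)
Conditions: NaH, THF, 0 °C; then 5, 0 °C to rt
Reagents that add atoms: none
Why: C-Alkylation of the sodium enolate of the β-keto phosphonate by the primary allylic bromide (SN2) installs the C1–C6 bond; the new stereocentre is racemic and is destroyed in step 5.

Step 4
Reactants: 6 dimethyl [(3Z)-6-acetoxy-4-methyl-1-(5-methylhex-4-enoyl)hex-3-en-1-yl]phosphonate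
Product: 7 dimethyl [(3Z)-6-hydroxy-4-methyl-1-(5-methylhex-4-enoyl)hex-3-en-1-yl]phosphonate
Conditions: K2CO3, MeOH, 0 °C
Reagents that add atoms: none
Why: Base-catalysed transesterification with methanol should remove the acetate under conditions that leave the β-keto phosphonate intact.

Step 5
Reactants: 7 dimethyl [(3Z)-6-hydroxy-4-methyl-1-(5-methylhex-4-enoyl)hex-3-en-1-yl]phosphonate
Product: 9 5-methyl-1-(4-methylcyclohexa-1,4-dien-1-yl)hex-4-en-1-one, via keto-phosphonate aldehyde 8 (not isolated)
Conditions: Dess–Martin periodinane, NaHCO3, CH2Cl2, 0 °C; then LiCl, i-Pr2NEt, MeCN, rt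
Reagents that add atoms: none
Why: Dess–Martin oxidation gives the β,γ-unsaturated aldehyde 8, whose stabilised phosphonate carbanion (the future spiro carbon C6) adds to the aldehyde carbon C5 and eliminates dimethyl phosphate through the oxaphosphetane, an intramolecular Horner–Wadsworth–Emmons olefination under mild LiCl/amine conditions. Ring B closes in a 6-exo-trig addition to the carbonyl group, the (Z)-trisubstituted C2=C3 alkene of the tether holding C1 and C4 cis so that the chain can reach. No stereocentre is created, and the racemic phosphonate carbon becomes sp2. The selectivity needed is regiochemical: the enone double bond must lie at C5=C6 and not at C1=C6, which is secured because C6 alone carries the phosphonate and C5 alone is the aldehyde. That position is what later lets hydride enter at C5 through the s-cis enone and so fix the enol-ether geometry at C6=C7. Weak base at room temperature is chosen to avoid conjugation of the skipped diene or its aromatisation.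

Step 6
Reactants: 9 5-methyl-1-(4-methylcyclohexa-1,4-dien-1-yl)hex-4-en-1-one
Product: 10 3-[(2R)-3,3-dimethyloxiran-2-yl]-1-[(1R,6S)-6-methyl-7-oxabicyclo[4.1.0]hept-3-en-3-yl]propan-1-one
Conditions: 1,2:4,5-di-O-isopropylidene-β-D-erythro-2,3-hexodiulo-2,6-pyranose (30 mol% per alkene), Oxone (KHSO5), K2CO3, Bu4NHSO4, MeCN/dimethoxymethane/aq. buffer pH 10.5, 0 °C
Reagents that add atoms: potassium peroxymonosulfate (KHSO5), [K+].[O-]S(=O)(=O)OO
Why: Shi asymmetric epoxidation: the chiral dioxirane attacks only the two electron-rich trisubstituted alkenes (the enone is inert) through the spiro transition state, so one ketone enantiomer should give the (R)-side-chain epoxide (precursor of C10) and the ring-B epoxide with oxygen on the face that will carry chlorine at C3.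

Step 7
Reactants: 10 3-[(2R)-3,3-dimethyloxiran-2-yl]-1-[(1R,6S)-6-methyl-7-oxabicyclo[4.1.0]hept-3-en-3-yl]propan-1-one
Product: 11 (4S)-4-bromo-1-[(4S,5S)-5-bromo-4-hydroxy-4-methylcyclohex-1-en-1-yl]-5-hydroxy-5-methylhexan-1-one
Conditions: Li2NiBr4, THF, 0 °C to rt; aq. work-up
Reagents that add atoms: dilithium tetrabromonickelate (Li2NiBr4), [Li+].[Li+].Br[Ni-2](Br)(Br)Br
Why: Soft bromide from Li2NiBr4 should open each epoxide by SN2 attack at the less substituted carbon with inversion, which sets the C2–Br and C10–Br centres and leaves each tertiary carbinol trans to bromine.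

Step 8
Reactants: 11 (4S)-4-bromo-1-[(4S,5S)-5-bromo-4-hydroxy-4-methylcyclohex-1-en-1-yl]-5-hydroxy-5-methylhexan-1-one
Product: 12 (4S)-4-bromo-1-[(4S,5S)-5-bromo-4-chloro-4-methylcyclohex-1-en-1-yl]-5-chloro-5-methylhexan-1-one
Conditions: HCl (4 M in dioxane), ZnCl2 (cat.), CH2Cl2, −20 to 0 °C
Reagents that add atoms: hydrogen chloride, Cl
Why: Lucas-type SN1 substitution with neighbouring-group participation: each tertiary carbinol should ionise to a bromiranium ion with the anti bromine and chloride reopen it at the tertiary carbon, so that C3–Cl forms with overall retention (trans to C2–Br) and C10 stays untouched.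

Step 9
Reactants: 12 (4S)-4-bromo-1-[(4S,5S)-5-bromo-4-chloro-4-methylcyclohex-1-en-1-yl]-5-chloro-5-methylhexan-1-one
Product: 13 triethyl{[(1E,4S)-4-bromo-1-[(3S,4S)-3-bromo-4-chloro-4-methylcyclohexylidene]-5-chloro-5-methylhexyl]oxy}silane
Conditions: RhCl(PPh3)3 (2 mol%), Et3SiH, benzene, 50 °C
Reagents that add atoms: triethylsilane, CC[SiH](CC)CC
Why: Rhodium-catalysed 1,4-hydrosilylation: hydride is delivered to C5 and silicon to oxygen within the s-cis-bound enone, which should give the tetrasubstituted enol ether with oxygen cis to C5 and the C8 chain cis to C1, without touching the alkyl halides.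

Step 10
Reactants: 13 triethyl{[(1E,4S)-4-bromo-1-[(3S,4S)-3-bromo-4-chloro-4-methylcyclohexylidene]-5-chloro-5-methylhexyl]oxy}silane
Product: 14 (4S,6R,8S,9S)-4,8-dibromo-9-chloro-5,5,9-trimethylspiro[5.5]undecan-1-one
Conditions: TiCl4, CH2Cl2, −78 to −40 °C
Reagents that add atoms: none
Why: Proposed new method: TiCl4 should ionise the side-chain tertiary chloride with anchimeric help from the C10 bromine to a bromiranium ion, which the enol-ether carbon C6 opens at C11 anti to bromine through a chair transition state (bromine equatorial, C1 axial and C5 equatorial on ring A as dictated by the enol-ether geometry, attack on the ring-B face cis to C2–Br); this sets C6 and retains C10, while the ring-B chloride can only ionise reversibly because no nucleophile can reach it; the closest known reaction types are the TiCl4-mediated α-tert-alkylation of silyl enol ethers by tertiary chlorides (Reetz alkylation) and the solvolytic cyclisation of vicinal bromochlorides onto alkenes.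

Step 11
Reactants: 14 (4S,6R,8S,9S)-4,8-dibromo-9-chloro-5,5,9-trimethylspiro[5.5]undecan-1-one
Product: 15 (4S,6S,8S,9S)-4,8-dibromo-9-chloro-5,5,9-trimethyl-1-methylidenespiro[5.5]undecane
Conditions: Cp2TiMe2, toluene, 70 °C
Reagents that add atoms: dimethyltitanocene (Cp2TiMe2), C[Ti](C)(C1C=CC=C1)C1C=CC=C1
Why: Petasis methylenation through the non-basic titanium carbene Cp2Ti=CH2 should convert the hindered C7 ketone into the methylidene group without enolisation, so that the γ-bromide at C10 and all stereocentres survive.

**Compound list**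

1 | dimethyl (2-oxopropyl)phosphonate | CC(=O)CP(=O)(OC)OC | starting material
2 | 1-bromo-3-methylbut-2-ene | CC(C)=CCBr | starting material
3 | dimethyl (6-methyl-2-oxohept-5-en-1-yl)phosphonate | CC(C)=CCCC(=O)CP(=O)(OC)OC | intermediate
4 | 4-methyl-3,6-dihydro-2H-pyran | CC1=CCOCC1 | starting material
5 | (3Z)-5-bromo-3-methylpent-3-en-1-yl acetate | CC(=O)OCC/C(C)=C\CBr | intermediate
6 | dimethyl [(3Z)-6-acetoxy-4-methyl-1-(5-methylhex-4-enoyl)hex-3-en-1-yl]phosphonate (racemic) | CC(C)=CCCC(=O)C(C/C=C(C)\CCOC(C)=O)P(=O)(OC)OC | intermediate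
7 | dimethyl [(3Z)-6-hydroxy-4-methyl-1-(5-methylhex-4-enoyl)hex-3-en-1-yl]phosphonate (racemic) | CC(C)=CCCC(=O)C(C/C=C(C)\CCO)P(=O)(OC)OC | intermediate
8 | dimethyl [(3Z)-4-methyl-1-(5-methylhex-4-enoyl)-6-oxohex-3-en-1-yl]phosphonate (racemic) | CC(C)=CCCC(=O)C(C/C=C(C)\CC=O)P(=O)(OC)OC | intermediate
9 | 5-methyl-1-(4-methylcyclohexa-1,4-dien-1-yl)hex-4-en-1-one | CC(C)=CCCC(=O)C1=CCC(C)=CC1 | intermediate
10 | 3-[(2R)-3,3-dimethyloxiran-2-yl]-1-[(1R,6S)-6-methyl-7-oxabicyclo[4.1.0]hept-3-en-3-yl]propan-1-one | CC1(C)O[C@@H]1CCC(=O)C2=CC[C@]3(C)O[C@@H]3C2 | intermediate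
11 | (4S)-4-bromo-1-[(4S,5S)-5-bromo-4-hydroxy-4-methylcyclohex-1-en-1-yl]-5-hydroxy-5-methylhexan-1-one | CC(C)(O)[C@@H](Br)CCC(=O)C1=CC[C@](C)(O)[C@@H](Br)C1 | intermediate
12 | (4S)-4-bromo-1-[(4S,5S)-5-bromo-4-chloro-4-methylcyclohex-1-en-1-yl]-5-chloro-5-methylhexan-1-one | CC(C)(Cl)[C@@H](Br)CCC(=O)C1=CC[C@](C)(Cl)[C@@H](Br)C1 | intermediate
13 | triethyl{[(1E,4S)-4-bromo-1-[(3S,4S)-3-bromo-4-chloro-4-methylcyclohexylidene]-5-chloro-5-methylhexyl]oxy}silane | CC[Si](CC)(CC)O/C(=C1\CC[C@](C)(Cl)[C@@H](Br)C1)CC[C@H](Br)C(C)(C)Cl | intermediate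
14 | (4S,6R,8S,9S)-4,8-dibromo-9-chloro-5,5,9-trimethylspiro[5.5]undecan-1-one | O=C1CC[C@H](Br)C(C)(C)[C@]12CC[C@](C)(Cl)[C@@H](Br)C2 | intermediate
15 | (4S,6S,8S,9S)-4,8-dibromo-9-chloro-5,5,9-trimethyl-1-methylidenespiro[5.5]undecane | C=C1CC[C@H](Br)C(C)(C)[C@]12CC[C@](C)(Cl)[C@@H](Br)C2 | target

**Step count.** Total: 11 steps. Longest linear sequence: 10 steps (steps 1 and 3–11; step 2 makes the side fragment 5).

**The three steps most likely to fail**

1. Step 10 (proposed new method). What may go wrong: competitive ionisation of the ring-B tertiary chloride with loss of HCl or halide scrambling; O-alkylation or protodesilylation of the enol ether; failure to join two fully substituted carbons; closure through a boat, which would invert C6. Fallback with known chemistry: starting from 13, fluoride-mediated triflation (CsF, PhNTf2, DME, rt) should give, with retention of geometry, the enol triflate (1E,4S)-4-bromo-1-[(3S,4S)-3-bromo-4-chloro-4-methylcyclohexylidene]-5-chloro-5-methylhexyl trifluoromethanesulfonate F1. Negishi methylation (MeZnCl, Pd(PPh3)4, THF, 40 °C) then gives the tetrasubstituted alkene (1S,2S)-2-bromo-4-[(2Z,5S)-5-bromo-6-chloro-6-methylheptan-2-ylidene]-1-chloro-1-methylcyclohexane F2. Solvolytic ionisation of its side-chain bromochloride in (CF3)2CHOH at rt, capture of the bromiranium ion by the alkene through the same chair, and loss of a proton from the C7 methyl group should lead directly to 15, so that steps 10 and 11 are replaced.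

2. Step 8. What may go wrong: E1 loss of water or HCl from ring B followed by aromatisation of the cyclohexenyl ketone; participation of the ketone oxygen at the side-chain cation; chloride attack at the secondary carbon. Fallback: starting from 11, the two tertiary alcohols are silylated (Et3SiOTf, 2,6-lutidine, CH2Cl2, −78 °C) to the enone (4S)-4-bromo-1-[(4S,5S)-5-bromo-4-methyl-4-(triethylsilyloxy)cyclohex-1-en-1-yl]-5-methyl-5-(triethylsilyloxy)hexan-1-one F3. Hydrosilylation as in step 9 gives the enol ether triethyl{[(1E,4S)-4-bromo-1-[(3S,4S)-3-bromo-4-methyl-4-(triethylsilyloxy)cyclohexylidene]-5-methyl-5-(triethylsilyloxy)hexyl]oxy}silane F4. TiCl4 (CH2Cl2, −78 °C) then ionises both tertiary C–O bonds with bromine assistance; the side-chain bromiranium ion is captured by the enol ether and the ring-B one by chloride from the titanium reagent. The route is rejoined at 14 without exposing the enone to Brønsted acid.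

3. Step 9. What may go wrong: hydride delivery through the s-trans conformer or equilibration of a rhodium enolate, which would write the opposite enol-ether geometry and so the opposite C10/C6 relationship; 1,2-hydrosilylation; hydrodehalogenation. Fallback: starting from 12, uncatalysed conjugate reduction with catecholborane (THF, rt), which can proceed only through the s-cis enone in a six-membered transition state, should give the boron enolate 2-{[(1E,4S)-4-bromo-1-[(3S,4S)-3-bromo-4-chloro-4-methylcyclohexylidene]-5-chloro-5-methylhexyl]oxy}-1,3,2-benzodioxaborole F5 of the required geometry. F5 is cyclised directly with TiCl4 as in step 10, rejoining the route at 14.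

**Further compounds**

F1 | step 10 | (1E,4S)-4-bromo-1-[(3S,4S)-3-bromo-4-chloro-4-methylcyclohexylidene]-5-chloro-5-methylhexyl trifluoromethanesulfonate | FC(F)(F)S(=O)(=O)O/C(=C1\CC[C@](C)(Cl)[C@@H](Br)C1)CC[C@H](Br)C(C)(C)Cl
F2 | step 10 | (1S,2S)-2-bromo-4-[(2Z,5S)-5-bromo-6-chloro-6-methylheptan-2-ylidene]-1-chloro-1-methylcyclohexane | C/C(=C1\CC[C@](C)(Cl)[C@@H](Br)C1)CC[C@H](Br)C(C)(C)Cl
F3 | step 8 | (4S)-4-bromo-1-[(4S,5S)-5-bromo-4-methyl-4-(triethylsilyloxy)cyclohex-1-en-1-yl]-5-methyl-5-(triethylsilyloxy)hexan-1-one | CC[Si](CC)(CC)OC(C)(C)[C@@H](Br)CCC(=O)C1=CC[C@](C)(O[Si](CC)(CC)CC)[C@@H](Br)C1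
F4 | step 8 | triethyl{[(1E,4S)-4-bromo-1-[(3S,4S)-3-bromo-4-methyl-4-(triethylsilyloxy)cyclohexylidene]-5-methyl-5-(triethylsilyloxy)hexyl]oxy}silane | CC[Si](CC)(CC)O/C(=C1\CC[C@](C)(O[Si](CC)(CC)CC)[C@@H](Br)C1)CC[C@H](Br)C(C)(C)O[Si](CC)(CC)CC
F5 | step 9 | 2-{[(1E,4S)-4-bromo-1-[(3S,4S)-3-bromo-4-chloro-4-methylcyclohexylidene]-5-chloro-5-methylhexyl]oxy}-1,3,2-benzodioxaborole | B1(Oc2ccccc2O1)O/C(=C3\CC[C@](C)(Cl)[C@@H](Br)C3)CC[C@H](Br)C(C)(C)Cl
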